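## The problem

Compound 12 is an achiral diaryl ether. Ring A is a methyl benzoate numbered C1 (ester), C2 (prenyloxy), C4 (methyl) and C6 (aryloxy); ring B is numbered C1' (ether oxygen), C2' (hydroxymethyl), C4' and C6' (methoxy). There is no stereocentre and no configured double bond, so the task is one of connectivity and chemoselectivity only. The central ether oxygen lies between three ortho substituents (the ester on ring A, the hydroxymethyl and a methoxy group on ring B) and both rings are electron-rich, which makes a direct aryl–oxygen coupling or an aromatic substitution unattractive. The two oxygens flanking the ester must end up different, one as prenyl ether and one as aryl ether, so they are best introduced in different ways and not by desymmetrising a 2,6-dihydroxybenzoate. Fragile groups are the prenyl aryl ether (acid, Claisen shift on heating, hydrogenation, zerovalent palladium), the benzylic alcohol ortho to the ether oxygen (as an alkoxide it can attack the ring A ester and close an eight-membered lactone) and the methyl ester. The feature that opens the key step is the acetate-type pattern of ring A, which maps onto dehydroacetic acid 5 as follows: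

| Ring A of 12 | Dehydroacetic acid 5 |
|---|---|
| ester carbon | lactone carbonyl C2 |
| C1 | C3 |
| C2 and its oxygen | acetyl carbonyl carbon and its oxygen |
| C3 | acetyl methyl |
| C4 and its methyl | C6 and its methyl |
| C5 | C5 |
| C6 and its oxygen | C4 and its oxygen |

## Retrosynthesis

**12 from 11.** The last cut is the O–Si bond of the triisopropylsilyl ether 11. The benzylic oxygen has to be masked from the moment ring B is attached to a pyranone. A free alkoxide ortho to the ether oxygen could add to pyranone C4 through a six-membered spiro intermediate and shift the pyranone from the phenolic to the benzylic oxygen, and later it could attack the ester. A triisopropylsilyl group survives carbonate, magnesium methoxide in hot methanol and alkylation, and buffered fluoride removes it without touching the ester or the prenyl ether.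

**11 from 10.** The O–prenyl bond is cut next, leading to phenol 10. The prenyl group cannot be carried earlier, because its oxygen is only created in the ring-forming step as a free hydroxyl. This is also an advantage: the two ortho oxygens of ring A differ by origin, so no desymmetrisation is needed, and the acid- and heat-sensitive prenyl ether appears after all ring-forming chemistry. The forward step is a Williamson etherification of a hydrogen-bonded salicylate hydroxyl.

**10 from 7.** Ring A of 10 is opened at its C3–C4 bond (an aldol retron after formal addition of water) and its ester is reconnected as a lactone. This gives the 3-acetyl-4-aryloxypyranone 7, via the open-chain keto ester 8 and the cyclic aldol 9. Against cutting the diaryl ether C–O bond of 10 directly, this cut removes the whole problem of a tri-ortho-substituted aryl–oxygen coupling. The ether oxygen is already attached to the carbon that becomes ring A C6 before that carbon is aromatic. The precursor 7 has one ring fewer in its carbon framework and is assembled from two stable pieces. The forward reaction must open the lactone with methoxide without exchanging the aryloxy group, and it must close the aldol from the acetyl methyl onto the liberated methyl ketone and not the reverse.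

**7 from 4 and 6.** The vinylic C4–O bond of 7 is cut to the ring B phenol 4 and the 4-chloropyranone 6. Pyranone C4 in 6 is a vinylogous acid chloride carbon activated by both the lactone and the acetyl carbonyl, so the hindered phenoxide is introduced by addition–elimination under mild carbonate conditions. The forward step needs only O-selectivity, which is assured because both ortho positions and the para position of 4 are substituted.

**6 from 5.** The C–Cl bond goes back to the enolic hydroxyl of dehydroacetic acid 5, a bulk chemical that contains all eight carbons of ring A, its methyl group and its ester carbonyl in the correct order. A deoxychlorination of a vinylogous acid is required.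

**4 from 1.** The silyl ether 4 comes from the salicyl alcohol 3 by selective silylation of the primary hydroxyl. Diol 3 comes from the salicylaldehyde 2 by hydride reduction, and 2 from commercial 2,4-dimethoxyphenol 1 by cutting the C–C bond ortho to the hydroxyl (ortho-formylation). Phenol 1 has a single free ortho position, so the regiochemistry is fixed by the substrate. The aldehyde is reduced and protected before the coupling so that no alkoxide is ever generated next to the pyranone.

## Roads not taken

**Alternative 1:** Ring B instead of ring A is built, by cutting C1'–C2' and C3'–C4'. A ring A phenol that already carries ester, methyl and prenyloxy groups would be O-alkylated at an sp3 carbon and converted into the 4-aryloxy-1,3-dimethoxy-1-silyloxybutadiene A2. Cycloaddition of A2 to methyl (E)-3-nitroacrylate A3, then loss of the nitro group and of one methoxy group from the adduct, would close ring B and give the diaryl ether A1.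
- Merits: the congested ether bond is made by a simple alkylation; the nitro group fixes the regiochemistry, since the nucleophilic diene terminus bearing the aryloxy group bonds to the carbon β to nitro; no protecting group is needed.
- Weak points: ring A has to be obtained as a 2,6-dioxygenated benzoate and desymmetrised beforehand, so the hardest substitution pattern is not created by the plan. A tetra-oxygenated diene with a bulky group on its reacting terminus is hydrolytically labile and slow to add. A1 has ring B at the wrong oxidation pattern: the 4'-hydroxyl must be methylated and the ring B ester reduced to the hydroxymethyl group beside the ring A ester.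
- Comparison: in step count this road is comparable, perhaps one step shorter, and it is free of protecting groups; that must be conceded. The chosen plan sets against it that ring A with its two different ortho oxygens is created from a commodity pyranone, that no late ester-versus-ester differentiation is needed, and that the prenyl ether is introduced only after ring formation.

**Alternative 2:** The O–C6 bond and the C1–carboxyl bond of ring A are cut together. Fluoride-induced elimination from the silyl triflate A5 would generate the aryne. The aryloxide of 4 adds at the aryne carbon remote from the allyloxy group, and the resulting aryl anion, flanked by both oxygens, is carboxylated in situ to the acid A4.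
- Merits: this is the most convergent plan. One operation forms the hindered ether with an electrophile reactive enough to ignore ortho substituents, and it places the carboxyl carbon between the two oxygens under the inductive control of the alkoxy group.
- Weak points: A5 needs a multistep synthesis from a symmetric resorcinol, including a desymmetrising mono-allylation. The aryloxide is partly tied up as a carbonate under carboxylation conditions, and protonation of the aryl anion competes. The fluoride source endangers the silyl ether. An allyl group must stand in for prenyl, because the prenyl methyls would offer the aryne an ene pathway; esterification, allyl-to-prenyl exchange by cross-metathesis and desilylation therefore still follow A4.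
- Comparison: in convergence and in tolerance of steric crowding this road is better. The chosen plan answers with a clearly shorter sequence (eight steps against roughly twelve), bulk starting materials, and direct installation of the prenyl group.

**Alternative 3:** Ring A is cut at C4–C5 and C6–C1. The 3-carbomethoxypyranone A8, carrying the prenyloxy and methyl groups, would add the aryl ethynyl ether A7 across its C3 and C6 positions. Decarboxylative cycloreversion of the bridged adduct would aromatise to A6, which is identical with compound 11.
- Merits: it shares the pyranone-to-arene idea and is convergent. The polarity of both partners fixes the regiochemistry (the nucleophilic terminal carbon of A7 bonds to C6 of A8). After the key step only the desilylation remains, one operation fewer than in the chosen route.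
- Weak points: A8 is an electron-rich 4-alkoxy-6-methylpyranone and a reluctant partner for an electron-rich alkyne. Temperatures are to be expected at which the prenyl enol ether of A8 can undergo a Claisen shift to C3. A7 must be made from the hindered phenol 4 in at least two further steps, and aryl alkynyl ethers are prone to hydration and oligomerisation.
- Comparison: in post-cyclisation steps this road is better, and in total step count about equal. The chosen plan sets against it a precursor 7 made by one substitution from stable materials and a ring closure in methanol at reflux instead of a forcing thermal cycloaddition.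

Key step: step 6

Remark on the chemistry: the target has no stereocentre, so the SMILES carry no stereodescriptors except for the transient alkene of 8. In the IUPAC name of 10 the hydroxyl has locant 6 and the aryloxy group locant 2; in the ring A numbering used in the discussion these are C2 and C6. 2,4-Dimethoxyphenol, dehydroacetic acid, Mg(OMe)2 in methanol and 1-bromo-3-methylbut-2-ene are taken as commercial.

## Route

Step 1
Reactants: 1 2,4-dimethoxyphenol
Product: 2 2-hydroxy-3,5-dimethoxybenzaldehyde
Conditions: MgCl2, Et3N, (CH2O)n, MeCN, reflux; then 1 M HCl
Reagents that add atoms: paraformaldehyde (as formaldehyde), C=O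
Why: Magnesium-mediated ortho-formylation of a phenol (Casnati–Skattebøl): the magnesium phenoxide of 1 directs formaldehyde to the single free ortho position and a second equivalent of formaldehyde acts as hydride acceptor, so the aldehyde is obtained directly and the other ring positions are not touched.

Step 2
Reactants: 2 2-hydroxy-3,5-dimethoxybenzaldehyde
Product: 3 2-(hydroxymethyl)-4,6-dimethoxyphenol
Conditions: NaBH4, MeOH, 0 °C; then aq. NH4Cl
Reagents that add atoms: none
Why: Borohydride reduction of a salicylaldehyde to the salicyl alcohol; because 3 is electron-rich and can lose water to an ortho-quinone methide under acid, the work-up is kept neutral and the crude diol is carried on at once.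

Step 3
Reactants: 3 2-(hydroxymethyl)-4,6-dimethoxyphenol
Product: 4 2,4-dimethoxy-6-(triisopropylsilyloxymethyl)phenol
Conditions: TIPSCl, imidazole, DMF, 0 °C to rt
Reagents that add atoms: chlorotriisopropylsilane, CC(C)[Si](Cl)(C(C)C)C(C)C
Why: Silylation with a bulky silyl chloride and imidazole distinguishes the unhindered primary hydroxyl from the phenol, which is flanked on both sides and hydrogen-bonded, as is usual for salicyl alcohols; the phenol stays free for step 5.

Step 4
Reactants: 5 dehydroacetic acid (3-acetyl-4-hydroxy-6-methyl-2H-pyran-2-one)
Product: 6 3-acetyl-4-chloro-6-methyl-2H-pyran-2-one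
Conditions: POCl3, Et3N, MeCN, 60 °C; then ice-water
Reagents that add atoms: phosphoryl chloride, O=P(Cl)(Cl)Cl
Why: Deoxychlorination of a vinylogous carboxylic acid, as practised on 4-hydroxypyran-2-ones and 4-hydroxycoumarins: O-phosphorylation of the C4 hydroxyl and addition–elimination of chloride give the vinylogous acid chloride 6, which is used without storage.

Step 5
Reactants: 4 2,4-dimethoxy-6-(triisopropylsilyloxymethyl)phenol; 6 3-acetyl-4-chloro-6-methyl-2H-pyran-2-one
Product: 7 3-acetyl-4-[2,4-dimethoxy-6-(triisopropylsilyloxymethyl)phenoxy]-6-methyl-2H-pyran-2-one
Conditions: K2CO3, MeCN, 0 °C to rt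
Reagents that add atoms: none
Why: Nucleophilic vinylic substitution by addition–elimination at pyranone C4, which is β to both the lactone and the acetyl carbonyl and carries chloride; the phenoxide of 4 can react only through oxygen because its ortho and para positions are substituted, and the silyl ether keeps the benzylic oxygen out of play.

Step 6
Reactants: 7 3-acetyl-4-[2,4-dimethoxy-6-(triisopropylsilyloxymethyl)phenoxy]-6-methyl-2H-pyran-2-one
Product: 10 methyl 2-[2,4-dimethoxy-6-(triisopropylsilyloxymethyl)phenoxy]-6-hydroxy-4-methylbenzoate, via open-chain keto ester 8 (not isolated), via racemic cyclic aldol 9 (not isolated)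
Conditions: Mg(OMe)2, MeOH, 0 °C then reflux; then 1 M HCl
Reagents that add atoms: magnesium methoxide, [Mg+2].[O-]C.[O-]C
Why: Proposed new method: methoxide bound to magnesium is expected to add to the lactone carbonyl (pyranone C2) of 7 in a coordination–insertion manner and to open the ring to the methyl ester 8, first as the extended magnesium enolate of the freed 2-oxopropyl ketone. In that anion the C2=C3 bond of 8 has little double-bond character, so the acetyl group can rotate syn to the 2-oxopropyl arm, and proton exchange in methanol gives the tautomer in which the acetyl methyl is enolised and the 2-oxopropyl carbonyl is a free ketone. That enolate adds to the ketone in a 6-(enolendo)-exo-trig aldol closure, forming the bond between the former acetyl methyl carbon and pyranone C6 (C3–C4 of ring A) and giving 9. E1cB loss of water from 9 and enolisation of the resulting cyclohexadienone give the arene 10, whose new hydroxyl is the former acetyl oxygen, and chelation of the salicylate by magnesium makes the sequence irreversible. The closest known reaction type is the Mg(OMe)2- or KOH-induced opening of 4-oxygenated pyran-2-ones bearing a ketone side chain with aldol aromatisation to resorcylate esters, together with the base cyclisation of acyclic 2,4,6-triketones to orcinol-type arenes in which a terminal methyl is likewise the nucleophile; a 3-acetyl-4-aryloxypyranone has not been taken through such a sequence. The stereocentre of 9 is formed as a racemate and is erased by the dehydration, so no stereocontrol is involved. Two selectivities are needed: attack at the lactone carbonyl and not addition–elimination at pyranone C4, which the two ortho substituents of ring B shielding C4 and the low free-methoxide concentration of Mg(OMe)2 should favour; and the direction of the aldol, which is set because the acetyl carbonyl is a vinylogous aryl carbonate held in the magnesium acylacetate chelate and hence a poor electrophile, whereas the 2-oxopropyl ketone is isolated (the reverse closure would give the 4-hydroxy-6-methyl isomer).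

Step 7
Reactants: 10 methyl 2-[2,4-dimethoxy-6-(triisopropylsilyloxymethyl)phenoxy]-6-hydroxy-4-methylbenzoate
Product: 11 methyl 2-[2,4-dimethoxy-6-(triisopropylsilyloxymethyl)phenoxy]-4-methyl-6-(3-methylbut-2-enyloxy)benzoate
Conditions: prenyl bromide, K2CO3, DMF, rt
Reagents that add atoms: 1-bromo-3-methylbut-2-ene (prenyl bromide), CC(C)=CCBr
Why: Williamson etherification of the salicylate hydroxyl with an allylic bromide under carbonate conditions; the phenol is the only acidic site, O-alkylation at the primary terminus is the normal course in a dipolar aprotic solvent, and the ester, silyl ether and diaryl ether are inert.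

Step 8
Reactants: 11 methyl 2-[2,4-dimethoxy-6-(triisopropylsilyloxymethyl)phenoxy]-4-methyl-6-(3-methylbut-2-enyloxy)benzoate
Product: 12 methyl 2-[2-(hydroxymethyl)-4,6-dimethoxyphenoxy]-4-methyl-6-(3-methylbut-2-enyloxy)benzoate (CNP0573678.0)
Conditions: Bu4NF, AcOH, THF, 0 °C to rt
Reagents that add atoms: none
Why: Fluoride cleavage of a primary silyl ether; buffering with acetic acid keeps the liberated benzylic oxygen protonated, so neither transesterification onto the neighbouring ring A ester (eight-membered lactone) nor ester cleavage by basic fluoride should occur, and the prenyl ether is untouched.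

## Compound list

1 | 2,4-dimethoxyphenol | COc1ccc(O)c(OC)c1 | starting material
2 | 2-hydroxy-3,5-dimethoxybenzaldehyde | O=Cc1cc(OC)cc(OC)c1O | intermediate
3 | 2-(hydroxymethyl)-4,6-dimethoxyphenol | OCc1cc(OC)cc(OC)c1O | intermediate
4 | 2,4-dimethoxy-6-(triisopropylsilyloxymethyl)phenol | CC(C)[Si](OCc1cc(OC)cc(OC)c1O)(C(C)C)C(C)C | intermediate
5 | dehydroacetic acid (3-acetyl-4-hydroxy-6-methyl-2H-pyran-2-one) | CC(=O)C1=C(O)C=C(C)OC1=O | starting material
6 | 3-acetyl-4-chloro-6-methyl-2H-pyran-2-one | CC(=O)C1=C(Cl)C=C(C)OC1=O | intermediate
7 | 3-acetyl-4-[2,4-dimethoxy-6-(triisopropylsilyloxymethyl)phenoxy]-6-methyl-2H-pyran-2-one | CC(=O)C1=C(Oc2c(CO[Si](C(C)C)(C(C)C)C(C)C)cc(OC)cc2OC)C=C(C)OC1=O | intermediate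
8 | methyl (2E)-2-acetyl-3-[2,4-dimethoxy-6-(triisopropylsilyloxymethyl)phenoxy]-5-oxohex-2-enoate (geometry as first formed; it equilibrates through the enolate) | COC(=O)/C(C(C)=O)=C(\CC(C)=O)Oc1c(CO[Si](C(C)C)(C(C)C)C(C)C)cc(OC)cc1OC | intermediate (not isolated)
9 | methyl 2-[2,4-dimethoxy-6-(triisopropylsilyloxymethyl)phenoxy]-4-hydroxy-4-methyl-6-oxocyclohex-1-ene-1-carboxylate (racemic) | COC(=O)C1=C(Oc2c(CO[Si](C(C)C)(C(C)C)C(C)C)cc(OC)cc2OC)CC(C)(O)CC1=O | intermediate (not isolated)
10 | methyl 2-[2,4-dimethoxy-6-(triisopropylsilyloxymethyl)phenoxy]-6-hydroxy-4-methylbenzoate | COC(=O)c1c(O)cc(C)cc1Oc1c(CO[Si](C(C)C)(C(C)C)C(C)C)cc(OC)cc1OC | intermediate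
11 | methyl 2-[2,4-dimethoxy-6-(triisopropylsilyloxymethyl)phenoxy]-4-methyl-6-(3-methylbut-2-enyloxy)benzoate | COC(=O)c1c(OCC=C(C)C)cc(C)cc1Oc1c(CO[Si](C(C)C)(C(C)C)C(C)C)cc(OC)cc1OC | intermediate
12 | methyl 2-[2-(hydroxymethyl)-4,6-dimethoxyphenoxy]-4-methyl-6-(3-methylbut-2-enyloxy)benzoate | COC(=O)c1c(OCC=C(C)C)cc(C)cc1Oc1c(CO)cc(OC)cc1OC | target

## Step count and least certain steps

Total step count: 8. Longest linear sequence: 7 steps (steps 1, 2, 3, 5, 6, 7, 8 from 2,4-dimethoxyphenol); the dehydroacetic acid branch adds step 4 and joins at step 5.

**Step 6 (key step, proposed new method).** Several processes could take over: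
- exchange of the aryloxy group for methoxide by addition–elimination at pyranone C4, before or instead of lactone opening;
- closure of 8 in the reverse aldol direction, or in a Claisen sense from the terminal methyl onto the ester;
- retro-Claisen loss of the acetyl group.

The fallback uses known chemistry and leaves the pyranone branch. It sets out from phenol 4 and returns at 10.
- Commercial methyl 2,6-dihydroxy-4-methylbenzoate F1 would be mono-benzylated (BnBr, K2CO3, acetone) to methyl 2-(benzyloxy)-6-hydroxy-4-methylbenzoate F2.
- F2 would be converted with Tf2O and pyridine into methyl 2-(benzyloxy)-4-methyl-6-(trifluoromethylsulfonyloxy)benzoate F3.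
- F3 would be coupled with 4 under Pd(OAc)2, 2-(di-tert-butylphosphino)-2',4',6'-triisopropylbiphenyl and K3PO4 in toluene at 100 °C (Buchwald–Hartwig diaryl ether synthesis) to methyl 2-(benzyloxy)-6-[2,4-dimethoxy-6-(triisopropylsilyloxymethyl)phenoxy]-4-methylbenzoate F4.
- Hydrogenolysis of the benzyl ether (H2, Pd/C, EtOAc) would give 10.

A benzyl and not a prenyl ether is carried through the coupling because zerovalent palladium would ionise an allylic aryl ether.

**Step 5.** The addition–elimination may be slow because the nucleophile is a doubly ortho-substituted phenoxide, so base-induced self-condensation through the acidic methyl groups of 6, or hydrolysis of 6, may compete. The fallback changes the order of events. It sets out from aldehyde 2 and chloride 6 and returns at 7.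
- The smaller, planar phenoxide of 2 (K2CO3, MeCN) would give 2-[(3-acetyl-6-methyl-2-oxo-2H-pyran-4-yl)oxy]-3,5-dimethoxybenzaldehyde F5.
- The aldehyde would be reduced selectively (NaBH4, THF–MeOH, −40 °C, AcOH quench) to 3-acetyl-4-[2-(hydroxymethyl)-4,6-dimethoxyphenoxy]-6-methyl-2H-pyran-2-one F6.
- F6 would be silylated at once with TIPSOTf and 2,6-lutidine, before the alcohol can shift onto pyranone C4, to give 7.

**Step 4.** Chlorination may occur at the enolised acetyl oxygen instead of at pyranone C4, and the vinylogous acid chloride may hydrolyse on work-up. The fallback replaces deoxychlorination by sulfonylation. It sets out from 5 and returns at 7.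
- TsCl and Et3N in CH2Cl2 would give the stable, crystalline enol sulfonate 3-acetyl-6-methyl-2-oxo-2H-pyran-4-yl 4-methylbenzenesulfonate F7.
- F7 would undergo the same addition–elimination with 4 and K2CO3 to give 7.

**Step 8.** The fluoride-generated benzylic alkoxide may attack the neighbouring methyl ester (lactonisation to the eight-membered ring, or acyl transfer), or basic fluoride may cleave the ester. The fallback reverses the last two operations. It sets out from 10 and returns at 12.
- The silyl ether would be removed first with aqueous HF in MeCN, which is admissible because no prenyl ether is yet present, giving methyl 2-hydroxy-6-[2-(hydroxymethyl)-4,6-dimethoxyphenoxy]-4-methylbenzoate F8.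
- The phenol of F8 would then be prenylated chemoselectively (prenyl bromide, K2CO3, acetone), since carbonate deprotonates only the phenol, to give 12.

## Further compounds

F1 | step 6 | methyl 2,6-dihydroxy-4-methylbenzoate | COC(=O)c1c(O)cc(C)cc1O
F2 | step 6 | methyl 2-(benzyloxy)-6-hydroxy-4-methylbenzoate | COC(=O)c1c(O)cc(C)cc1OCc1ccccc1
F3 | step 6 | methyl 2-(benzyloxy)-4-methyl-6-(trifluoromethylsulfonyloxy)benzoate | COC(=O)c1c(OCc2ccccc2)cc(C)cc1OS(=O)(=O)C(F)(F)F
F4 | step 6 | methyl 2-(benzyloxy)-6-[2,4-dimethoxy-6-(triisopropylsilyloxymethyl)phenoxy]-4-methylbenzoate | COC(=O)c1c(OCc2ccccc2)cc(C)cc1Oc1c(CO[Si](C(C)C)(C(C)C)C(C)C)cc(OC)cc1OC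
F5 | step 5 | 2-[(3-acetyl-6-methyl-2-oxo-2H-pyran-4-yl)oxy]-3,5-dimethoxybenzaldehyde | CC(=O)C1=C(Oc2c(C=O)cc(OC)cc2OC)C=C(C)OC1=O
F6 | step 5 | 3-acetyl-4-[2-(hydroxymethyl)-4,6-dimethoxyphenoxy]-6-methyl-2H-pyran-2-one | CC(=O)C1=C(Oc2c(CO)cc(OC)cc2OC)C=C(C)OC1=O
F7 | step 4 | 3-acetyl-6-methyl-2-oxo-2H-pyran-4-yl 4-methylbenzenesulfonate | CC(=O)C1=C(OS(=O)(=O)c2ccc(C)cc2)C=C(C)OC1=O
F8 | step 8 | methyl 2-hydroxy-6-[2-(hydroxymethyl)-4,6-dimethoxyphenoxy]-4-methylbenzoate | COC(=O)c1c(O)cc(C)cc1Oc1c(CO)cc(OC)cc1OC
A1 | alternative 1 | methyl 2-[4-hydroxy-2-methoxy-6-(methoxycarbonyl)phenoxy]-4-methyl-6-(3-methylbut-2-enyloxy)benzoate | COC(=O)c1c(OCC=C(C)C)cc(C)cc1Oc1c(C(=O)OC)cc(O)cc1OC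
A2 | alternative 1 | methyl 2-{[2,4-dimethoxy-4-(trimethylsilyloxy)buta-1,3-dien-1-yl]oxy}-4-methyl-6-(3-methylbut-2-enyloxy)benzoate (mixture of double-bond isomers) | COC(O[Si](C)(C)C)=CC(OC)=COc1cc(C)cc(OCC=C(C)C)c1C(=O)OC
A3 | alternative 1 | methyl (E)-3-nitroacrylate | COC(=O)/C=C/[N+](=O)[O-]
A4 | alternative 2 | 2-(allyloxy)-6-[2,4-dimethoxy-6-(triisopropylsilyloxymethyl)phenoxy]-4-methylbenzoic acid | OC(=O)c1c(OCC=C)cc(C)cc1Oc1c(CO[Si](C(C)C)(C(C)C)C(C)C)cc(OC)cc1OC
A5 | alternative 2 | 3-(allyloxy)-5-methyl-2-(trimethylsilyl)phenyl trifluoromethanesulfonate | C=CCOc1cc(C)cc(OS(=O)(=O)C(F)(F)F)c1[Si](C)(C)C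
A6 | alternative 3 | methyl 2-[2,4-dimethoxy-6-(triisopropylsilyloxymethyl)phenoxy]-4-methyl-6-(3-methylbut-2-enyloxy)benzoate (identical with 11) | COC(=O)c1c(OCC=C(C)C)cc(C)cc1Oc1c(CO[Si](C(C)C)(C(C)C)C(C)C)cc(OC)cc1OC
A7 | alternative 3 | 1-(ethynyloxy)-2,4-dimethoxy-6-(triisopropylsilyloxymethyl)benzene | C#COc1c(CO[Si](C(C)C)(C(C)C)C(C)C)cc(OC)cc1OC
A8 | alternative 3 | methyl 6-methyl-4-(3-methylbut-2-enyloxy)-2-oxo-2H-pyran-3-carboxylate | COC(=O)C1=C(OCC=C(C)C)C=C(C)OC1=O
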